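(Readings and results are simulated on assumed constants, and the scatter is random.)

1. Our vessel is closed, stirred and isothermal. The solid substrate starts undissolved in the reagent solution.

| flask | solid substrate | reagent | remark | time |
|---|---|---|---|---|
| south-east | 0.20 M | 0.80 M | run made earlier |  |
| flask | 0.40 M | 0.800 M |  | 50 min |

- south-east (time / min: target / %): 0.833: 5; 1.33: 15; 2.00: 25; 4.00: 47; 6.00: 61; 10.0: 74

(readings scatter by 1.5 percentage points)

- as a solid, counted per litre of solution: solid substrate
- at the start none of the solid substrate is in solution

- Thursday's: doubling the dissolution coefficient of the solid substrate, all else as stated
- Friday's: doubling the solubility of the solid substrate, all else as stated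
- Sunday's: doubling the amount of reagent, all else as stated

* target at 50 min, in percent of the solid substrate charged
* the change that raises the amount of target at 50 min, in percent of the solid substrate charged most ("none" if none brings more than 2 percentage points) (Thursday's / Friday's / Sunday's / none)
* amount of target at 50 min, in percent of the solid substrate charged, after Friday's

2. The nearest run is the south-east run: the same reagent charge, but half the solid substrate. That gives 4.00 equivalents of reagent there and 2.00 in the flask, with solid substrate the limiting reagent in both.

3. We read one quantity from that run. Its target curve climbs at 0.0140 M min⁻¹ around 5.00 min and at 0.00650 M min⁻¹ around 8.00 min. This gives 2.71 min for the closing half-time, the time in which the climb of c(target) slows to half. It is a reading and carries the scatter.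

4. The flask is read after 18.5 closing half-times of the south-east run, so we take it to stand at its end. With fewer equivalents of reagent, our own expectation is an end in percent below the south-east run's, though we put no figure on it.

5. The forecast gives 82% (74% to 93%), 82% after Friday's (74% to 94%) and Sunday's as best, holding: “Dissolution is then finished, or at least not limiting”.

6. The mechanism, now shown:

    2 solid substrate → homo dimer (k = 0.00800 M⁻¹ s⁻¹)
    solid substrate ⇌ dissolved substrate, rate k2*(cs2 - [dissolved substrate]) while solid is left; crystals form when [dissolved substrate] > cs2 (solubility = 0.190 M, k = 0.0230 s⁻¹)
    dissolved substrate + reagent ⇌ target (K = 12.0 M⁻¹, k = 0.00490 M⁻¹ s⁻¹)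

The flask gives 65.5%, and the best change is Friday's, which gains 11 percentage points and reaches 76.2%, against 7.7 points for Sunday's and 4.5 points for Thursday's. The closing half-time of the south-east run carries over: in this flask the step dissolved substrate + reagent ⇌ target by itself relaxes, both ways together, with a half-life of 3.56 min, and the same flask read at 3.0 h, 66.4 closing half-times, stands at 65.5%. Half of the homo dimer turnover up to 50 min is done by 0.487 min, sooner than the 2.9 min forward half-life of dissolved substrate with reagent at the charged concentrations. Counted as two substrate each, homo dimer holds 24.3% of the charge at 5.00 min and 24.3% at 50.0 min.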